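**Retrosynthetic overview**
1. Kanzonol I ⇒ its 4′-O-TIPS ether ⇒ an acyclic (R)-1-aryloxy-3-arylpropan-2-ol. One operation makes the C4–C4a bond, the chroman ring and C3: the B-ring shifts 1,2 (future C4 → C3) through a phenonium ion, which the A-ring then traps by Friedel–Crafts closure.
2. The carbinol ⇒ A-ring (R)-glycidyl ether + 8-lithiated B-ring chromene (epoxide opening). The three-carbon unit and all chirality come from (S)-epichlorohydrin.
3. A-ring ⇒ resorcinol: O-methylation, C2 prenylation by ortho-lithiation, C5 hydroxylation by C–H borylation/oxidation.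
4. B-ring ⇒ cyclohexane-1,3-dione + prenal: pyran annulation, aromatisation to the chromen-5-ol, silylation, oxygen-directed C8 lithiation.
5. Ring order: B-ring pyran, then B-ring arene (aromatisation); the A-ring arene is carried from resorcinol; the central dihydropyran is closed last.

Assumption: the target SMILES defines the (3R)-isoflavan, and (S)-epichlorohydrin is used as bought in ≥99% ee.

**Step 1**
Reactants: 1 resorcinol
Product: 2 1,3-dimethoxybenzene
Conditions: MeI, K2CO3, acetone, reflux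
Reagents that add atoms: iodomethane, CI
Why: Williamson ether synthesis; both phenoxide oxygens are methylated by SN2 on MeI.

**Step 2**
Reactants: 2 1,3-dimethoxybenzene; 3 prenyl bromide (1-bromo-3-methylbut-2-ene)
Product: 5 1,3-dimethoxy-2-(3-methylbut-2-en-1-yl)benzene, via 2,6-dimethoxyphenyllithium 4 (not isolated)
Conditions: n-BuLi, THF, 0 °C→rt; CuBr·SMe2 (10 mol %), then 3, −78→0 °C
Reagents that add atoms: none
Why: Directed ortho-metalation removes the C2–H flanked by both methoxy groups, and copper-assisted SN2 coupling with the primary allylic bromide gives the linear prenyl arene.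

**Step 3**
Reactants: 5 1,3-dimethoxy-2-(3-methylbut-2-en-1-yl)benzene
Product: 7 3,5-dimethoxy-4-(3-methylbut-2-en-1-yl)phenol, via arylboronic pinacol ester 6 (not isolated)
Conditions: [Ir(OMe)(cod)]2 (1.5 mol %), dtbpy (3 mol %), B2pin2 (0.6 equiv), cyclohexane, 70 °C; then 30% H2O2, aq NaOH, THF, 0 °C
Reagents that add atoms: hydrogen peroxide, OO
Why: Iridium-catalysed C–H borylation is sterically controlled, so only C5–H (no ortho substituent) reacts, and alkaline peroxide oxidises the C–B bond to the phenol without touching the trisubstituted alkene (borylation/oxidation).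

**Step 4**
Reactants: 7 3,5-dimethoxy-4-(3-methylbut-2-en-1-yl)phenol; 8 (S)-epichlorohydrin
Product: 10 (R)-2-{[3,5-dimethoxy-4-(3-methylbut-2-en-1-yl)phenoxy]methyl}oxirane, via (S)-chlorohydrin ether 9 (not isolated)
Conditions: 8 (3 equiv), K2CO3, MeCN, 70 °C
Reagents that add atoms: none
Why: Williamson-type glycidylation in which the phenoxide opens the epoxide at its CH2 end and the alkoxide of 9 recloses on the CH2Cl carbon, so no bond to the stereocentre is broken and (S)-8 gives the (R)-glycidyl ether (the descriptor changes only through CIP priorities).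

**Step 5**
Reactants: 11 cyclohexane-1,3-dione; 12 3-methylbut-2-enal (prenal)
Product: 14 2,2-dimethyl-7,8-dihydro-2H-chromen-5(6H)-one, via Knoevenagel dienedione 13 (not isolated)
Conditions: ethylenediammonium diacetate (10 mol %), MeOH, rt
Reagents that add atoms: none
Why: Formal [3+3] annulation: Knoevenagel condensation gives oxatriene 13, which closes by oxa-6π electrocyclisation to the 2H-pyran.

**Step 6**
Reactants: 14 2,2-dimethyl-7,8-dihydro-2H-chromen-5(6H)-one
Product: 18 2,2-dimethyl-2H-chromen-5-ol, via α-selanyl ketone 15 (not isolated), via selenoxide 16 (not isolated), via cyclohexadienone tautomer 17 (not isolated)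
Conditions: LDA, THF, −78 °C; PhSeCl, −78 °C; then 30% H2O2, pyridine, CH2Cl2, 0 °C→rt
Reagents that add atoms: none
Why: Kinetic α′-deprotonation and selenenylation at C6, then selenoxide syn-elimination, give dienone 17, whose enolisation is driven by aromatisation.

**Step 7**
Reactants: 18 2,2-dimethyl-2H-chromen-5-ol
Product: 19 [(2,2-dimethyl-2H-chromen-5-yl)oxy]triisopropylsilane
Conditions: TIPSCl, imidazole, DMF, rt
Reagents that add atoms: chlorotriisopropylsilane, CC(C)[Si](Cl)(C(C)C)C(C)C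
Why: Standard phenol silylation; the bulky TIPS ether survives organolithium chemistry, cannot direct metalation and shields C6.

**Step 8**
Reactants: 19 [(2,2-dimethyl-2H-chromen-5-yl)oxy]triisopropylsilane; 10 (R)-2-{[3,5-dimethoxy-4-(3-methylbut-2-en-1-yl)phenoxy]methyl}oxirane
Product: 21 (R)-1-[3,5-dimethoxy-4-(3-methylbut-2-en-1-yl)phenoxy]-3-{2,2-dimethyl-5-[(triisopropylsilyl)oxy]-2H-chromen-8-yl}propan-2-ol, via 8-lithiochromene 20 (not isolated)
Conditions: 19 (1.3 equiv), n-BuLi (1.25 equiv), TMEDA, Et2O, 0 °C→rt; CuI (10 mol %), then 10 (1.0 equiv), THF, −40→0 °C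
Reagents that add atoms: none
Why: Directed ortho-metalation by the pyran oxygen occurs at C8 (C6 is blocked by OTIPS), and copper-catalysed SN2 opening of the epoxide at its CH2 end leaves the stereocentre untouched.

**Step 9**
Reactants: 21 (R)-1-[3,5-dimethoxy-4-(3-methylbut-2-en-1-yl)phenoxy]-3-{2,2-dimethyl-5-[(triisopropylsilyl)oxy]-2H-chromen-8-yl}propan-2-ol
Product: 25 Kanzonol I [(R)-8-[5,7-dimethoxy-6-(3-methylbut-2-en-1-yl)chroman-3-yl]-2,2-dimethyl-2H-chromen-5-ol], via secondary triflate 22 (not isolated), via phenonium ion 23 (not isolated), via TIPS-protected isoflavan 24 (not isolated)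
Conditions: Tf2O (1.1 equiv), 2,6-di-tert-butyl-4-methylpyridine (2.5 equiv), CH2Cl2, −78→0 °C; then TBAF (4 equiv), THF, 0 °C→rt
Reagents that add atoms: none
Why: Proposed new method: an enantiospecific phenonium-relay Friedel–Crafts annulation. Triflate 22 is flanked by an inductively deactivating CH2OAr group, so it does not ionise unassisted; instead the ipso carbon of the 2,4-dioxygenated B-ring displaces it from the rear (Ar1-3 participation) to give phenonium ion 23 with inversion at the carbinol carbon. The tethered phloroglucinol-type A-ring (two equivalent ortho carbons) then opens the cyclopropane at the less hindered CH2 end through a six-membered transition state, whereas attack at the secondary carbon would need a strained five-membered closure. The B-ring therefore ends on C3 with (R)-carbinol → (3R) transfer while C4–C4a and the chroman ring form, the hindered pyridine buffers TfOH so the prenyl and chromene alkenes survive, and fluoride then cleaves the aryl TIPS ether of 24. Closest known reaction types: Cram-type phenonium solvolysis with 1,2-aryl migration of β-aryl sulfonates, and Friedel–Crafts cycloalkylation of 3-aryloxypropyl electrophiles to chromans.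

**Compound list**
1 | resorcinol | Oc1cccc(O)c1 | starting material
2 | 1,3-dimethoxybenzene | COc1cccc(OC)c1 | intermediate
3 | prenyl bromide (1-bromo-3-methylbut-2-ene) | CC(C)=CCBr | starting material
4 | 2,6-dimethoxyphenyllithium | COc1cccc(OC)c1[Li] | intermediate (not isolated)
5 | 1,3-dimethoxy-2-(3-methylbut-2-en-1-yl)benzene | COc1cccc(OC)c1CC=C(C)C | intermediate
6 | 2-[3,5-dimethoxy-4-(3-methylbut-2-en-1-yl)phenyl]-4,4,5,5-tetramethyl-1,3,2-dioxaborolane | COc1cc(B2OC(C)(C)C(C)(C)O2)cc(OC)c1CC=C(C)C | intermediate (not isolated)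
7 | 3,5-dimethoxy-4-(3-methylbut-2-en-1-yl)phenol | COc1cc(O)cc(OC)c1CC=C(C)C | intermediate
8 | (S)-epichlorohydrin | ClC[C@@H]1CO1 | starting material
9 | (S)-1-chloro-3-[3,5-dimethoxy-4-(3-methylbut-2-en-1-yl)phenoxy]propan-2-ol | ClC[C@@H](O)COc1cc(OC)c(CC=C(C)C)c(OC)c1 | intermediate (not isolated)
10 | (R)-2-{[3,5-dimethoxy-4-(3-methylbut-2-en-1-yl)phenoxy]methyl}oxirane | COc1cc(OC[C@H]2CO2)cc(OC)c1CC=C(C)C | intermediate
11 | cyclohexane-1,3-dione | O=C1CCCC(=O)C1 | starting material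
12 | 3-methylbut-2-enal (prenal) | CC(C)=CC=O | starting material
13 | 2-(3-methylbut-2-en-1-ylidene)cyclohexane-1,3-dione | CC(C)=CC=C1C(=O)CCCC1=O | intermediate (not isolated)
14 | 2,2-dimethyl-7,8-dihydro-2H-chromen-5(6H)-one | CC1(C)C=CC2=C(O1)CCCC2=O | intermediate
15 | 2,2-dimethyl-6-(phenylselanyl)-7,8-dihydro-2H-chromen-5(6H)-one (racemic) | CC1(C)C=CC2=C(O1)CCC([Se]c1ccccc1)C2=O | intermediate (not isolated)
16 | 2,2-dimethyl-6-(phenylseleninyl)-7,8-dihydro-2H-chromen-5(6H)-one (stereoisomer mixture) | CC1(C)C=CC2=C(O1)CCC([Se](=O)c1ccccc1)C2=O | intermediate (not isolated)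
17 | 2,2-dimethyl-2H-chromen-5(8H)-one | CC1(C)C=CC2=C(O1)CC=CC2=O | intermediate (not isolated)
18 | 2,2-dimethyl-2H-chromen-5-ol | CC1(C)C=Cc2c(O)cccc2O1 | intermediate
19 | [(2,2-dimethyl-2H-chromen-5-yl)oxy]triisopropylsilane | CC(C)[Si](Oc1cccc2OC(C)(C)C=Cc12)(C(C)C)C(C)C | intermediate
20 | {2,2-dimethyl-5-[(triisopropylsilyl)oxy]-2H-chromen-8-yl}lithium | [Li]c1ccc(O[Si](C(C)C)(C(C)C)C(C)C)c2C=CC(C)(C)Oc12 | intermediate (not isolated)
21 | (R)-1-[3,5-dimethoxy-4-(3-methylbut-2-en-1-yl)phenoxy]-3-{2,2-dimethyl-5-[(triisopropylsilyl)oxy]-2H-chromen-8-yl}propan-2-ol | CC(C)[Si](Oc1ccc(C[C@@H](O)COc2cc(OC)c(CC=C(C)C)c(OC)c2)c2OC(C)(C)C=Cc12)(C(C)C)C(C)C | intermediate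
22 | (R)-1-[3,5-dimethoxy-4-(3-methylbut-2-en-1-yl)phenoxy]-3-{2,2-dimethyl-5-[(triisopropylsilyl)oxy]-2H-chromen-8-yl}propan-2-yl trifluoromethanesulfonate | CC(C)[Si](Oc1ccc(C[C@@H](OS(=O)(=O)C(F)(F)F)COc2cc(OC)c(CC=C(C)C)c(OC)c2)c2OC(C)(C)C=Cc12)(C(C)C)C(C)C | intermediate (not isolated)
23 | phenonium (spiro-cyclopropane arenium) triflate: B-ring ipso carbon bridges the former ArCH2 and the inverted carbinol carbon; spiro centre not defined | CC(C)[Si]([O+]=C1C=CC2(C[C@H]2COc2cc(OC)c(CC=C(C)C)c(OC)c2)C2=C1C=CC(C)(C)O2)(C(C)C)C(C)C.[O-]S(=O)(=O)C(F)(F)F | intermediate (not isolated)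
24 | (R)-({8-[5,7-dimethoxy-6-(3-methylbut-2-en-1-yl)chroman-3-yl]-2,2-dimethyl-2H-chromen-5-yl}oxy)triisopropylsilane | CC(C)[Si](Oc1ccc([C@@H]2COc3cc(OC)c(CC=C(C)C)c(OC)c3C2)c2OC(C)(C)C=Cc12)(C(C)C)C(C)C | intermediate (not isolated)
25 | Kanzonol I, (R)-8-[5,7-dimethoxy-6-(3-methylbut-2-en-1-yl)chroman-3-yl]-2,2-dimethyl-2H-chromen-5-ol | COc1cc2c(c(OC)c1CC=C(C)C)C[C@H](c1ccc(O)c3c1OC(C)(C)C=C3)CO2 | target

**Totals**
Total step count: 9 (steps 1–4 build the A-ring glycidyl ether, steps 5–7 the B-ring, steps 8–9 join and cyclise).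
Longest linear sequence: 6 steps (steps 1, 2, 3, 4, 8, 9, from resorcinol).

**Three steps most likely to fail**

Step 3 (C–H borylation with the prenyl group present). The Ir–H/HBpin system may hydroborate or isomerise the prenyl alkene, and some ortho-to-OMe borylation is possible. The fallback sets out from 2 and comes back at 7, placing the oxygen before the alkene exists. Compound 2 is borylated under the same iridium conditions to 2-(3,5-dimethoxyphenyl)-4,4,5,5-tetramethyl-1,3,2-dioxaborolane F1 and oxidised (H2O2, NaOH) to 3,5-dimethoxyphenol F2. Silylation (TIPSCl, imidazole) gives (3,5-dimethoxyphenoxy)triisopropylsilane F3. n-BuLi in THF at 0 °C lithiates only between the two methoxy groups, the other positions being shielded by OTIPS, to give [2,6-dimethoxy-4-(triisopropylsilyloxy)phenyl]lithium F4. Trapping with 3 (CuBr·SMe2 cat.) gives [3,5-dimethoxy-4-(3-methylbut-2-en-1-yl)phenoxy]triisopropylsilane F5, and TBAF releases 7.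

Step 8 (oxygen-directed lithiation of 19). The weak tertiary-alkyl aryl ether director may give slow or unselective metalation, and butyllithium may add to the chromene alkene. The fallback sets out from 1 and comes back at 20, fixing the metalation site with a halogen that is in place before the pyran is built. Resorcinol is monobrominated (NBS, CH2Cl2, −78→0 °C) to 4-bromobenzene-1,3-diol F6. The less hindered hydroxyl para to bromine is silylated (TIPSCl 1.0 equiv, imidazole, 0 °C) to 2-bromo-5-[(triisopropylsilyl)oxy]phenol F7. The remaining hydroxyl is alkylated with 3-chloro-3-methylbut-1-yne (K2CO3, KI, CuI cat., acetone) to {4-bromo-3-[(2-methylbut-3-yn-2-yl)oxy]phenoxy}triisopropylsilane F8. Thermal propargyl Claisen rearrangement and ring closure (N,N-diethylaniline, 180 °C) can only use the carbon between the two oxygens and gives [(8-bromo-2,2-dimethyl-2H-chromen-5-yl)oxy]triisopropylsilane F9. Br/Li exchange (t-BuLi, 2 equiv, Et2O, −78 °C) then delivers 20, and step 8 continues from the copper/epoxide stage.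

Step 9 (the new phenonium-relay annulation). Possible failures are participation by the chromene oxygen instead of the arene (five-membered oxonium and loss of the pyran), five-membered Friedel–Crafts closure at the secondary carbon, or elimination to the cinnamyl aryl ether. The fallback uses only known chemistry (Evans alkylation, then Mitsunobu ring closure). It sets out from 19 (lithiated to 20 as in step 8) and from 7, and comes back at 24, which is desilylated with TBAF as in step 9.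
- B-ring side: 20 is trapped with oxirane (CuI cat.) to give 2-{2,2-dimethyl-5-[(triisopropylsilyl)oxy]-2H-chromen-8-yl}ethan-1-ol F10. Oxidation (TEMPO, PhI(OAc)2, MeCN/H2O) gives 2-{2,2-dimethyl-5-[(triisopropylsilyl)oxy]-2H-chromen-8-yl}acetic acid F11. N-Acylation of (R)-4-benzyloxazolidin-2-one (PivCl, Et3N, LiCl) gives (R)-4-benzyl-3-(arylacetyl)oxazolidin-2-one F12.
- A-ring side: phenol 7 is ortho-formylated (MgCl2, Et3N, paraformaldehyde, MeCN, reflux) to 6-hydroxy-2,4-dimethoxy-3-(3-methylbut-2-en-1-yl)benzaldehyde F13. O-Allylation (allyl bromide, K2CO3) gives 6-(allyloxy)-2,4-dimethoxy-3-(3-methylbut-2-en-1-yl)benzaldehyde F14. Reduction (NaBH4) gives [6-(allyloxy)-2,4-dimethoxy-3-(3-methylbut-2-en-1-yl)phenyl]methanol F15. Appel bromination (CBr4, PPh3, 0 °C, used crude) gives 1-(allyloxy)-2-(bromomethyl)-3,5-dimethoxy-4-(3-methylbut-2-en-1-yl)benzene F16.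
- Union and closure: alkylation of the sodium enolate of F12 (NaHMDS, THF, −78 °C) with F16 gives (R)-4-benzyl-3-[(R)-2-aryl-3-arylpropanoyl]oxazolidin-2-one F17, the (R)-auxiliary setting the (R) α-centre. LiBH4 gives (R)-3-[6-(allyloxy)-2,4-dimethoxy-3-(3-methylbut-2-en-1-yl)phenyl]-2-{2,2-dimethyl-5-[(triisopropylsilyl)oxy]-2H-chromen-8-yl}propan-1-ol F18. Pd(PPh3)4/morpholine removes the allyl group to give (R)-2-(3-hydroxy-2-{2,2-dimethyl-5-[(triisopropylsilyl)oxy]-2H-chromen-8-yl}propyl)-3,5-dimethoxy-4-(3-methylbut-2-en-1-yl)phenol F19. Mitsunobu cyclisation (PPh3, DIAD, THF) closes O1–C2 to give 24.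

**Further compounds**
F1 | step 3 | 2-(3,5-dimethoxyphenyl)-4,4,5,5-tetramethyl-1,3,2-dioxaborolane | COc1cc(OC)cc(B2OC(C)(C)C(C)(C)O2)c1
F2 | step 3 | 3,5-dimethoxyphenol | COc1cc(O)cc(OC)c1
F3 | step 3 | (3,5-dimethoxyphenoxy)triisopropylsilane | COc1cc(O[Si](C(C)C)(C(C)C)C(C)C)cc(OC)c1
F4 | step 3 | [2,6-dimethoxy-4-(triisopropylsilyloxy)phenyl]lithium | [Li]c1c(OC)cc(O[Si](C(C)C)(C(C)C)C(C)C)cc1OC
F5 | step 3 | [3,5-dimethoxy-4-(3-methylbut-2-en-1-yl)phenoxy]triisopropylsilane | COc1cc(O[Si](C(C)C)(C(C)C)C(C)C)cc(OC)c1CC=C(C)C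
F6 | step 8 | 4-bromobenzene-1,3-diol | Oc1ccc(Br)c(O)c1
F7 | step 8 | 2-bromo-5-[(triisopropylsilyl)oxy]phenol | Oc1cc(O[Si](C(C)C)(C(C)C)C(C)C)ccc1Br
F8 | step 8 | {4-bromo-3-[(2-methylbut-3-yn-2-yl)oxy]phenoxy}triisopropylsilane | C#CC(C)(C)Oc1cc(O[Si](C(C)C)(C(C)C)C(C)C)ccc1Br
F9 | step 8 | [(8-bromo-2,2-dimethyl-2H-chromen-5-yl)oxy]triisopropylsilane | Brc1ccc(O[Si](C(C)C)(C(C)C)C(C)C)c2C=CC(C)(C)Oc12
F10 | step 9 | 2-{2,2-dimethyl-5-[(triisopropylsilyl)oxy]-2H-chromen-8-yl}ethan-1-ol | OCCc1ccc(O[Si](C(C)C)(C(C)C)C(C)C)c2C=CC(C)(C)Oc12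
F11 | step 9 | 2-{2,2-dimethyl-5-[(triisopropylsilyl)oxy]-2H-chromen-8-yl}acetic acid | OC(=O)Cc1ccc(O[Si](C(C)C)(C(C)C)C(C)C)c2C=CC(C)(C)Oc12
F12 | step 9 | (R)-4-benzyl-3-(2-{2,2-dimethyl-5-[(triisopropylsilyl)oxy]-2H-chromen-8-yl}acetyl)oxazolidin-2-one | O=C(Cc1ccc(O[Si](C(C)C)(C(C)C)C(C)C)c2C=CC(C)(C)Oc12)N1[C@H](Cc2ccccc2)COC1=O
F13 | step 9 | 6-hydroxy-2,4-dimethoxy-3-(3-methylbut-2-en-1-yl)benzaldehyde | COc1cc(O)c(C=O)c(OC)c1CC=C(C)C
F14 | step 9 | 6-(allyloxy)-2,4-dimethoxy-3-(3-methylbut-2-en-1-yl)benzaldehyde | COc1cc(OCC=C)c(C=O)c(OC)c1CC=C(C)C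
F15 | step 9 | [6-(allyloxy)-2,4-dimethoxy-3-(3-methylbut-2-en-1-yl)phenyl]methanol | COc1cc(OCC=C)c(CO)c(OC)c1CC=C(C)C
F16 | step 9 | 1-(allyloxy)-2-(bromomethyl)-3,5-dimethoxy-4-(3-methylbut-2-en-1-yl)benzene | COc1cc(OCC=C)c(CBr)c(OC)c1CC=C(C)C
F17 | step 9 | (R)-4-benzyl-3-[(R)-3-[6-(allyloxy)-2,4-dimethoxy-3-(3-methylbut-2-en-1-yl)phenyl]-2-{2,2-dimethyl-5-[(triisopropylsilyl)oxy]-2H-chromen-8-yl}propanoyl]oxazolidin-2-one | COc1cc(OCC=C)c(C[C@H](c2ccc(O[Si](C(C)C)(C(C)C)C(C)C)c3C=CC(C)(C)Oc23)C(=O)N2[C@H](Cc3ccccc3)COC2=O)c(OC)c1CC=C(C)C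
F18 | step 9 | (R)-3-[6-(allyloxy)-2,4-dimethoxy-3-(3-methylbut-2-en-1-yl)phenyl]-2-{2,2-dimethyl-5-[(triisopropylsilyl)oxy]-2H-chromen-8-yl}propan-1-ol | COc1cc(OCC=C)c(C[C@H](c2ccc(O[Si](C(C)C)(C(C)C)C(C)C)c3C=CC(C)(C)Oc23)CO)c(OC)c1CC=C(C)C
F19 | step 9 | (R)-2-(3-hydroxy-2-{2,2-dimethyl-5-[(triisopropylsilyl)oxy]-2H-chromen-8-yl}propyl)-3,5-dimethoxy-4-(3-methylbut-2-en-1-yl)phenol | COc1cc(O)c(C[C@H](c2ccc(O[Si](C(C)C)(C(C)C)C(C)C)c3C=CC(C)(C)Oc23)CO)c(OC)c1CC=C(C)C
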